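Ring A is cut at C5=C6 and C8–C8a (tetralin numbering; chain C11–C16 with C18 on C11). The key step uses the fact that C6(CO2H)–C7(OH)–C8(OH) of ring A maps onto a 4-alkoxyacetoacetate while ring B is a trans-p-menthane: a Knoevenagel–aldol [3+3] benzannulation of benzyl 4-benzyloxyacetoacetate with the C4a-hydroxymethylene C8a-ketone builds ring A in one operation, with the ester beside C5–H. Its precursor is the bis-TBS hydroxymethylene ketone that already holds C1, C4, C11 and C15: C4 from (R)-carvone, C11 from a ligand-controlled CuH reduction of a carvone-derived butenolide, C15 from (S)-3-bromo-2-methylpropan-1-ol.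

Key step: step 13

Remark: target locants are used for all intermediates (C1 bears CH3, C4 the side chain; C11 bears C18H2O; C12–C14 are CH2; C15 bears CH3 and C16H2O).
Assumption: the (S)-bisphosphine is written in step 4; the antipode that delivers hydride to the required face of C11 is to be fixed by a test reduction, and a switch to the (R)-ligand changes nothing else.

Step 1
Reactants: 1 (R)-(−)-carvone
Product: 2 (5R)-5-(3-chloroprop-1-en-2-yl)-2-methylcyclohex-2-en-1-one
Conditions: Ca(OCl)2, solid CO2, CH2Cl2/H2O, 0 °C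
Reagents that add atoms: calcium hypochlorite, [Ca+2].[O-]Cl.[O-]Cl
Why: Hypochlorous acid released from Ca(OCl)2 and CO2 should chlorinate the electron-rich 1,1-disubstituted alkene in an ene-type allylic chlorination with double-bond shift, while the electron-poor enone alkene and the stereocentre C4 stay untouched.

Step 2
Reactants: 2 (5R)-5-(3-chloroprop-1-en-2-yl)-2-methylcyclohex-2-en-1-one; 3 sodium acrylate
Product: 4 2-[(1R)-4-methyl-5-oxocyclohex-3-en-1-yl]prop-2-en-1-yl prop-2-enoate
Conditions: n-Bu4NI (0.1 equiv), BHT (trace), DMF, 50 °C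
Reagents that add atoms: none
Why: SN2 displacement of the primary allylic chloride by the carboxylate (iodide-catalysed, Finkelstein type) should give the allyl acrylate, which brings in C12 and C13 and makes the chlorinated carbon C18; SN2 and SN2′ attack give the same product.

Step 3
Reactants: 4 2-[(1R)-4-methyl-5-oxocyclohex-3-en-1-yl]prop-2-en-1-yl prop-2-enoate
Product: 5 4-[(1R)-4-methyl-5-oxocyclohex-3-en-1-yl]furan-2(5H)-one
Conditions: second-generation Grubbs catalyst (5 mol%), toluene (0.01 M), 80 °C, argon sparge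
Reagents that add atoms: none
Why: Ring-closing metathesis between the acrylate and the 1,1-disubstituted alkene should close the β-substituted butenolide (C11=C12) with loss of ethene, the trisubstituted enone alkene being inert to the carbene.

Step 4
Reactants: 5 4-[(1R)-4-methyl-5-oxocyclohex-3-en-1-yl]furan-2(5H)-one
Product: 7 (4S)-4-[(1R,4R)-4-methyl-3-oxocyclohexyl]oxolan-2-one, via C1-epimeric keto lactone 6 (not isolated)
Conditions: Cu(OAc)2·H2O (5 mol%), (S)-DTBM-SEGPHOS (5.5 mol%), (EtO)2MeSiH (2.5 equiv), t-BuOH (3 equiv), toluene, 0 °C to rt; aq. NH4F work-up; then DBU (0.2 equiv), CH2Cl2, rt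
Reagents that add atoms: none
Why: Ligand-controlled asymmetric conjugate reduction with CuH (hydrosilylation type) should deliver hydride to C11, the β-carbon of the planar butenolide, from the face chosen by the bisphosphine, which sets C11 (S) under catalyst control because C4 lies outside the reacting ring, while the same CuH reduces the enone 1,4 and DBU then equilibrates the α-carbon C1 to the diequatorial trans ketone.

Step 5
Reactants: 7 (4S)-4-[(1R,4R)-4-methyl-3-oxocyclohexyl]oxolan-2-one
Product: 8 (4S)-4-[(1R,4R)-3-hydroxy-4-methylcyclohexyl]oxolan-2-ol (anomers; both C8a carbinol epimers)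
Conditions: i-Bu2AlH (3.2 equiv), CH2Cl2, −78 °C; aqueous potassium sodium tartrate work-up
Reagents that add atoms: none
Why: Partial reduction of the lactone at −78 °C should stop at the lactol (stable tetrahedral aluminate) while the ketone goes to the carbinol; the two new centres (C13 lactol, C8a carbinol) are not controlled and are erased in steps 7 and 10.

Step 6
Reactants: 9 (S)-3-bromo-2-methylpropan-1-ol
Product: 10 [(2S)-3-hydroxy-2-methylpropyl]triphenylphosphonium bromide
Conditions: PPh3 (1.1 equiv), MeCN, reflux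
Reagents that add atoms: triphenylphosphine, c1ccc(cc1)P(c1ccccc1)c1ccccc1
Why: SN2 quaternisation of triphenylphosphine by the primary bromide should give the hydroxy phosphonium salt without touching the stereocentre that becomes C15.

Step 7
Reactants: 8 (4S)-4-[(1R,4R)-3-hydroxy-4-methylcyclohexyl]oxolan-2-ol; 10 [(2S)-3-hydroxy-2-methylpropyl]triphenylphosphonium bromide
Product: 12 (2R,3Z,6S)-6-[(1R,4R)-3-hydroxy-4-methylcyclohexyl]-2-methylhept-3-ene-1,7-diol (C8a carbinol epimers), via oxido ylide 11 (not isolated)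
Conditions: 10 (3.5 equiv), NaN(SiMe3)2 (7 equiv), THF, 0 °C; then 8, 0 °C to 40 °C
Reagents that add atoms: none
Why: Wittig olefination of the open hydroxy-aldehyde form of the lactol with an excess of the γ-oxido ylide (the excess serves as base for the free hydroxyls, as is usual for lactols and anionic ylides) should join C13 to C14 and free C18–OH, giving the full C11–C16 chain; the mainly Z alkene geometry is irrelevant because it is hydrogenated next.

Step 8
Reactants: 12 (2R,3Z,6S)-6-[(1R,4R)-3-hydroxy-4-methylcyclohexyl]-2-methylhept-3-ene-1,7-diol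
Product: 13 (2S,6R)-2-[(1R,4R)-3-hydroxy-4-methylcyclohexyl]-6-methylheptane-1,7-diol (C8a carbinol epimers)
Conditions: H2 (1 atm), PtO2 (5 mol%), EtOAc, rt
Reagents that add atoms: none
Why: Heterogeneous hydrogenation should saturate the disubstituted alkene, platinum being preferred to palladium to suppress double-bond migration into the allylic stereocentre C15.

Step 9
Reactants: 13 (2S,6R)-2-[(1R,4R)-3-hydroxy-4-methylcyclohexyl]-6-methylheptane-1,7-diol
Product: 14 (2R,5R)-5-[(2S,6R)-1,7-bis(tert-butyldimethylsilyloxy)-6-methylheptan-2-yl]-2-methylcyclohexan-1-ol (C8a carbinol epimers)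
Conditions: TBSCl (2.1 equiv), imidazole (4 equiv), CH2Cl2, 0 °C
Reagents that add atoms: tert-butyldimethylsilyl chloride, CC(C)(C)[Si](C)(C)Cl
Why: Silylation with TBSCl and imidazole should be selective for the two primary hydroxyls (C16, C18) over the hindered secondary ring carbinol flanked by the C1 methyl.

Step 10
Reactants: 14 (2R,5R)-5-[(2S,6R)-1,7-bis(tert-butyldimethylsilyloxy)-6-methylheptan-2-yl]-2-methylcyclohexan-1-ol
Product: 15 (2R,5R)-5-[(2S,6R)-1,7-bis(tert-butyldimethylsilyloxy)-6-methylheptan-2-yl]-2-methylcyclohexan-1-one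
Conditions: (n-Pr4N)RuO4 (5 mol%), N-methylmorpholine N-oxide (1.5 equiv), 4 Å MS, CH2Cl2, rt
Reagents that add atoms: none
Why: Ley–Griffith oxidation should convert both carbinol epimers into the single C8a ketone under neutral conditions that spare the silyl ethers and the trans α-stereocentre C1.

Step 11
Reactants: 15 (2R,5R)-5-[(2S,6R)-1,7-bis(tert-butyldimethylsilyloxy)-6-methylheptan-2-yl]-2-methylcyclohexan-1-one
Product: 16 (2R,5S,6Z)-5-[(2S,6R)-1,7-bis(tert-butyldimethylsilyloxy)-6-methylheptan-2-yl]-6-(hydroxymethylidene)-2-methylcyclohexan-1-one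
Conditions: NaH (3 equiv), HCO2Et (10 equiv), EtOH (cat.), THF, 0 °C to rt; aq. NH4Cl work-up
Reagents that add atoms: ethyl formate, CCOC=O
Why: Claisen formylation under thermodynamic control should occur only at the C4a methylene, since only that product is held as a stable β-keto aldehyde enolate (acylation at the C1 methine is reversible), and it gives the chelated Z-hydroxymethylene ketone carrying C5.

Step 12
Reactants: 17 (benzyloxy)acetyl chloride; 18 Meldrum's acid; 19 benzyl alcohol
Product: 21 benzyl 4-(benzyloxy)-3-oxobutanoate, via acyl Meldrum's acid 20 (not isolated)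
Conditions: pyridine (2 equiv), CH2Cl2, 0 °C to rt; then 19 (1.2 equiv), toluene, 100 °C
Reagents that add atoms: none
Why: C-Acylation of Meldrum's acid followed by thermal cycloreversion to the acylketene and trapping with benzyl alcohol (the Meldrum's acid route to β-keto esters) should give the keto ester with loss of acetone and CO2.

Step 13
Reactants: 16 (2R,5S,6Z)-5-[(2S,6R)-1,7-bis(tert-butyldimethylsilyloxy)-6-methylheptan-2-yl]-6-(hydroxymethylidene)-2-methylcyclohexan-1-one; 21 benzyl 4-(benzyloxy)-3-oxobutanoate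
Product: 24 benzyl (5R,8S)-4-(benzyloxy)-8-[(2S,6R)-1,7-bis(tert-butyldimethylsilyloxy)-6-methylheptan-2-yl]-3-hydroxy-5-methyl-5,6,7,8-tetrahydronaphthalene-2-carboxylate, via Knoevenagel adduct 22 (not isolated), via 4a-H cyclohexadienone 23 (not isolated)
Conditions: piperidine (0.2 equiv), AcOH (0.2 equiv), 4 Å MS, toluene, rt to 40 °C; then DBU (2 equiv), 60 °C
Reagents that add atoms: none
Why: Piperidinium acetate turns the hydroxymethylene group into an iminium/vinylogous amide that is attacked by the doubly activated C6 methylene of 21, and loss of amine and water forges C5=C6 (Knoevenagel condensation, 22); DBU then enolises the benzyloxy-bearing C8 methylene, which adds to the C8a ketone, and E1cB loss of water gives dienone 23, whose C4a–H is removed in a final tautomerisation to the C7 phenol, so the sequence is redox-neutral. The closest known reaction type is the condensation of 2-hydroxymethylene cycloalkanones with acetoacetates or acetonedicarboxylates to ring-fused salicylates. Ring A is closed in a 6-(enolendo)-exo-trig aldol addition. No stereocentre is created. The regiochemistry required (CO2Bn on the carbon bonded to C5, OBn on the carbon bonded to C8a) should follow because the more acidic C6–H2 reacts first and the formyl-derived carbon is far more electrophilic than the ketone flanked by the C1 methyl. C1, the only enolisable stereocentre, is exposed to strong base only briefly before aromatisation removes its acidity, and the silyl ethers and benzyl groups are inert to both stages.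

Step 14
Reactants: 24 benzyl (5R,8S)-4-(benzyloxy)-8-[(2S,6R)-1,7-bis(tert-butyldimethylsilyloxy)-6-methylheptan-2-yl]-3-hydroxy-5-methyl-5,6,7,8-tetrahydronaphthalene-2-carboxylate
Product: 25 benzyl (5R,8S)-3,4-bis(benzyloxy)-8-[(2S,6R)-1,7-bis(tert-butyldimethylsilyloxy)-6-methylheptan-2-yl]-5-methyl-5,6,7,8-tetrahydronaphthalene-2-carboxylate
Conditions: BnBr (1.5 equiv), K2CO3 (2 equiv), n-Bu4NI (cat.), DMF, 50 °C
Reagents that add atoms: benzyl bromide, BrCc1ccccc1
Why: Williamson etherification of the chelated C7 phenoxide should mask the only phenol, so that the later acetylation can touch nothing but the two aliphatic hydroxyls.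

Step 15
Reactants: 25 benzyl (5R,8S)-3,4-bis(benzyloxy)-8-[(2S,6R)-1,7-bis(tert-butyldimethylsilyloxy)-6-methylheptan-2-yl]-5-methyl-5,6,7,8-tetrahydronaphthalene-2-carboxylate
Product: 26 benzyl (5R,8S)-3,4-bis(benzyloxy)-8-[(2S,6R)-1,7-dihydroxy-6-methylheptan-2-yl]-5-methyl-5,6,7,8-tetrahydronaphthalene-2-carboxylate
Conditions: HF·pyridine, pyridine, THF, 0 °C to rt
Reagents that add atoms: none
Why: Fluoride-driven cleavage of the two primary TBS ethers under buffered conditions should leave the benzyl ethers and the benzyl ester intact.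

Step 16
Reactants: 26 benzyl (5R,8S)-3,4-bis(benzyloxy)-8-[(2S,6R)-1,7-dihydroxy-6-methylheptan-2-yl]-5-methyl-5,6,7,8-tetrahydronaphthalene-2-carboxylate
Product: 27 benzyl (5R,8S)-8-[(2S,6R)-1,7-diacetoxy-6-methylheptan-2-yl]-3,4-bis(benzyloxy)-5-methyl-5,6,7,8-tetrahydronaphthalene-2-carboxylate
Conditions: Ac2O (3 equiv), pyridine, DMAP (cat.), CH2Cl2, rt
Reagents that add atoms: acetic anhydride, CC(=O)OC(C)=O
Why: DMAP-catalysed acylation should acetylate both primary alcohols, no other free hydroxyl being present.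

Step 17
Reactants: 27 benzyl (5R,8S)-8-[(2S,6R)-1,7-diacetoxy-6-methylheptan-2-yl]-3,4-bis(benzyloxy)-5-methyl-5,6,7,8-tetrahydronaphthalene-2-carboxylate
Product: 28 (5R,8S)-8-[(2S,6R)-1,7-diacetoxy-6-methylheptan-2-yl]-3,4-dihydroxy-5-methyl-5,6,7,8-tetrahydronaphthalene-2-carboxylic acid (CNP0245723.1)
Conditions: H2 (1 atm), 10% Pd/C, EtOAc/EtOH, rt; filtration under argon
Reagents that add atoms: none
Why: Hydrogenolysis over Pd/C should cleave the benzyl ester and both aryl benzyl ethers, while alkyl acetates, the arene and the benzylic stereocentres C1 and C4 are stable at one atmosphere, releasing the target.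

Compound list
1 | (R)-(−)-carvone, (5R)-2-methyl-5-(prop-1-en-2-yl)cyclohex-2-en-1-one | CC1=CC[C@H](CC1=O)C(=C)C | starting material
2 | (5R)-5-(3-chloroprop-1-en-2-yl)-2-methylcyclohex-2-en-1-one | ClCC(=C)[C@@H]1CC=C(C)C(=O)C1 | intermediate
3 | sodium acrylate | C=CC(=O)[O-].[Na+] | starting material
4 | 2-[(1R)-4-methyl-5-oxocyclohex-3-en-1-yl]prop-2-en-1-yl prop-2-enoate | C=CC(=O)OCC(=C)[C@@H]1CC=C(C)C(=O)C1 | intermediate
5 | 4-[(1R)-4-methyl-5-oxocyclohex-3-en-1-yl]furan-2(5H)-one | O=C1C=C(CO1)[C@@H]2CC=C(C)C(=O)C2 | intermediate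
6 | C1-epimeric keto lactone (not isolated), (4S)-4-[(1R)-4-methyl-3-oxocyclohexyl]oxolan-2-one as both epimers at the methyl-bearing carbon | O=C1C[C@H](CO1)[C@@H]2CCC(C)C(=O)C2 | intermediate
7 | (4S)-4-[(1R,4R)-4-methyl-3-oxocyclohexyl]oxolan-2-one | O=C1C[C@H](CO1)[C@@H]2CC[C@@H](C)C(=O)C2 | intermediate
8 | (4S)-4-[(1R,4R)-3-hydroxy-4-methylcyclohexyl]oxolan-2-ol, anomers and both C8a carbinol epimers | OC1C[C@H](CO1)[C@@H]2CC[C@@H](C)C(O)C2 | intermediate
9 | (S)-3-bromo-2-methylpropan-1-ol | OC[C@H](C)CBr | starting material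
10 | [(2S)-3-hydroxy-2-methylpropyl]triphenylphosphonium bromide | OC[C@H](C)C[P+](c1ccccc1)(c1ccccc1)c1ccccc1.[Br-] | intermediate
11 | oxido ylide (not isolated), sodium (2S)-2-methyl-3-(triphenyl-λ5-phosphanylidene)propan-1-olate | [Na+].[O-]C[C@H](C)C=P(c1ccccc1)(c1ccccc1)c1ccccc1 | intermediate
12 | (2R,3Z,6S)-6-[(1R,4R)-3-hydroxy-4-methylcyclohexyl]-2-methylhept-3-ene-1,7-diol, both C8a carbinol epimers | OC[C@H](C)/C=C\C[C@H](CO)[C@@H]1CC[C@@H](C)C(O)C1 | intermediate
13 | (2S,6R)-2-[(1R,4R)-3-hydroxy-4-methylcyclohexyl]-6-methylheptane-1,7-diol, both C8a carbinol epimers | OC[C@H](C)CCC[C@H](CO)[C@@H]1CC[C@@H](C)C(O)C1 | intermediate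
14 | (2R,5R)-5-[(2S,6R)-1,7-bis(tert-butyldimethylsilyloxy)-6-methylheptan-2-yl]-2-methylcyclohexan-1-ol, both C8a carbinol epimers | CC(C)(C)[Si](C)(C)OC[C@H](C)CCC[C@H](CO[Si](C)(C)C(C)(C)C)[C@@H]1CC[C@@H](C)C(O)C1 | intermediate
15 | (2R,5R)-5-[(2S,6R)-1,7-bis(tert-butyldimethylsilyloxy)-6-methylheptan-2-yl]-2-methylcyclohexan-1-one | CC(C)(C)[Si](C)(C)OC[C@H](C)CCC[C@H](CO[Si](C)(C)C(C)(C)C)[C@@H]1CC[C@@H](C)C(=O)C1 | intermediate
16 | (2R,5S,6Z)-5-[(2S,6R)-1,7-bis(tert-butyldimethylsilyloxy)-6-methylheptan-2-yl]-6-(hydroxymethylidene)-2-methylcyclohexan-1-one (key-step precursor) | CC(C)(C)[Si](C)(C)OC[C@H](C)CCC[C@H](CO[Si](C)(C)C(C)(C)C)[C@@H]1CC[C@@H](C)C(=O)/C1=C\O | intermediate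
17 | (benzyloxy)acetyl chloride | O=C(Cl)COCc1ccccc1 | starting material
18 | Meldrum's acid, 2,2-dimethyl-1,3-dioxane-4,6-dione | CC1(C)OC(=O)CC(=O)O1 | starting material
19 | benzyl alcohol | OCc1ccccc1 | starting material
20 | acyl Meldrum's acid (not isolated), 5-[2-(benzyloxy)-1-hydroxyethylidene]-2,2-dimethyl-1,3-dioxane-4,6-dione | CC1(C)OC(=O)C(=C(O)COCc2ccccc2)C(=O)O1 | intermediate
21 | benzyl 4-(benzyloxy)-3-oxobutanoate | O=C(CC(=O)OCc1ccccc1)COCc1ccccc1 | intermediate
22 | Knoevenagel adduct (not isolated), C5=C6 alkylidene keto ester on the C8a ketone, C4a epimers | CC(C)(C)[Si](C)(C)OC[C@H](C)CCC[C@H](CO[Si](C)(C)C(C)(C)C)[C@@H]1CC[C@@H](C)C(=O)C1C=C(C(=O)OCc1ccccc1)C(=O)COCc1ccccc1 | intermediate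
23 | 4a-H cyclohexadienone (not isolated), C4a epimers | CC(C)(C)[Si](C)(C)OC[C@H](C)CCC[C@H](CO[Si](C)(C)C(C)(C)C)[C@@H]1CC[C@@H](C)C2=C(OCc3ccccc3)C(=O)C(C(=O)OCc3ccccc3)=CC12 | intermediate
24 | benzyl (5R,8S)-4-(benzyloxy)-8-[(2S,6R)-1,7-bis(tert-butyldimethylsilyloxy)-6-methylheptan-2-yl]-3-hydroxy-5-methyl-5,6,7,8-tetrahydronaphthalene-2-carboxylate (key-step product) | CC(C)(C)[Si](C)(C)OC[C@H](C)CCC[C@H](CO[Si](C)(C)C(C)(C)C)[C@@H]1CC[C@@H](C)c2c1cc(C(=O)OCc1ccccc1)c(O)c2OCc1ccccc1 | intermediate
25 | benzyl (5R,8S)-3,4-bis(benzyloxy)-8-[(2S,6R)-1,7-bis(tert-butyldimethylsilyloxy)-6-methylheptan-2-yl]-5-methyl-5,6,7,8-tetrahydronaphthalene-2-carboxylate | CC(C)(C)[Si](C)(C)OC[C@H](C)CCC[C@H](CO[Si](C)(C)C(C)(C)C)[C@@H]1CC[C@@H](C)c2c1cc(C(=O)OCc1ccccc1)c(OCc1ccccc1)c2OCc1ccccc1 | intermediate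
26 | benzyl (5R,8S)-3,4-bis(benzyloxy)-8-[(2S,6R)-1,7-dihydroxy-6-methylheptan-2-yl]-5-methyl-5,6,7,8-tetrahydronaphthalene-2-carboxylate | OC[C@H](C)CCC[C@H](CO)[C@@H]1CC[C@@H](C)c2c1cc(C(=O)OCc1ccccc1)c(OCc1ccccc1)c2OCc1ccccc1 | intermediate
27 | benzyl (5R,8S)-8-[(2S,6R)-1,7-diacetoxy-6-methylheptan-2-yl]-3,4-bis(benzyloxy)-5-methyl-5,6,7,8-tetrahydronaphthalene-2-carboxylate | CC(=O)OC[C@H](C)CCC[C@H](COC(C)=O)[C@@H]1CC[C@@H](C)c2c1cc(C(=O)OCc1ccccc1)c(OCc1ccccc1)c2OCc1ccccc1 | intermediate
28 | (5R,8S)-8-[(2S,6R)-1,7-diacetoxy-6-methylheptan-2-yl]-3,4-dihydroxy-5-methyl-5,6,7,8-tetrahydronaphthalene-2-carboxylic acid | CC(=O)OC[C@H](C)CCC[C@H](COC(C)=O)[C@@H]1CC[C@@H](C)c2c1cc(C(=O)O)c(O)c2O | target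

Total step count: 17.
Longest linear sequence: 15 steps (1 to 28 through steps 1–5, 7–11 and 13–17).

Steps most likely to fail

Step 13 (key step). The ring closure may be incomplete or misdirected: the Knoevenagel adduct may cyclise through oxygen to a 2H-pyran or stall before the aldol at the hindered C8a ketone, and long exposure to base may epimerise C1 before aromatisation. Fallback: it sets out from 15 and 21 and comes back at 24. Keto ester 21 is heated with HC(OEt)3 and Ac2O to give the ethoxymethylene keto ester F1, which now carries C5. Ketone 15 is condensed with pyrrolidine (cat. TsOH, benzene, water removal) to its less substituted pyrrolidine enamine F2. Stork enamine addition–elimination of F2 at the ethoxymethylene carbon of F1 forms C4a–C5 with loss of ethanol and gives the iminium form of 22. The C8 enol then adds to the C8a iminium carbon, pyrrolidine is expelled to give 23, and tautomerisation gives 24. The nitrogen leaving group replaces the slow aldol dehydration, and the formyl ketone 16 is bypassed.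

Step 4. Facial discrimination at C11 may be insufficient if ligand and substrate bias are mismatched, and the lactone carbonyl may be over-reduced by the hydrosilane. Fallback: it sets out from 5 and comes back at 7. The two reductions are uncoupled, and C11 is set by dihydrogen addition instead of hydride conjugate addition. Asymmetric hydrogenation of the butenolide with H2 (50 atm) and Ru(OAc)2[(S)-BINAP] in MeOH, a known method for β-substituted butenolides, gives the enone lactone F3. Conjugate reduction of the enone with Li[BH(s-Bu)3] (THF, −78 °C) and DBU equilibration of C1 then give 7.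

Step 3. Ring closure at the hindered 1,1-disubstituted alkene may be slow, with competing acrylate dimerisation and catalyst decay. Fallback: it sets out from 2 and comes back at 5. The butenolide is closed by olefination of a ketone instead of metathesis. Chloride 2 is displaced with potassium (diethoxyphosphoryl)acetate (DMF, 50 °C) to give the phosphonoacetate F4. Selective ozonolysis of the electron-rich 1,1-disubstituted alkene (O3, CH2Cl2/MeOH, −78 °C; Me2S) gives the keto phosphonate F5. Intramolecular Horner–Wadsworth–Emmons reaction under mild conditions (LiCl, i-Pr2NEt, MeCN, 0 °C), kept short to protect the now enolisable C4, closes 5.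

Further compounds
F1 | step 13 | benzyl 4-(benzyloxy)-2-(ethoxymethylidene)-3-oxobutanoate | CCOC=C(C(=O)OCc1ccccc1)C(=O)COCc1ccccc1
F2 | step 13 | 1-[(3R,6R)-3-[(2S,6R)-1,7-bis(tert-butyldimethylsilyloxy)-6-methylheptan-2-yl]-6-methylcyclohex-1-en-1-yl]pyrrolidine | CC(C)(C)[Si](C)(C)OC[C@H](C)CCC[C@H](CO[Si](C)(C)C(C)(C)C)[C@@H]1CC[C@@H](C)C(N2CCCC2)=C1
F3 | step 4 | (4S)-4-[(1R)-4-methyl-5-oxocyclohex-3-en-1-yl]oxolan-2-one | O=C1C[C@H](CO1)[C@@H]2CC=C(C)C(=O)C2
F4 | step 3 | 2-[(1R)-4-methyl-5-oxocyclohex-3-en-1-yl]prop-2-en-1-yl (diethoxyphosphoryl)acetate | C=C(COC(=O)CP(=O)(OCC)OCC)[C@@H]1CC=C(C)C(=O)C1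
F5 | step 3 | 2-[(1R)-4-methyl-5-oxocyclohex-3-en-1-yl]-2-oxoethyl (diethoxyphosphoryl)acetate | O=C(COC(=O)CP(=O)(OCC)OCC)[C@@H]1CC=C(C)C(=O)C1
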